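Readings and results were generated by integration from invented constants, noise included.

- Once the feed is in, the substrate left, the target and a gap that neither reading shows add up to the whole charge, so what you need to know is how the reacted part divides.
- Wednesday's and Friday's runs differ in their acid. At 10.0 min, target was 0.392 of what had reacted on Wednesday and 0.474 on Friday, both readings with a scatter of 1 percentage point behind them.
- A straight line through those two readings, carried down to 0.600 mM of acid in your flask, gives an estimate of 0.350: this is the target's share of what has reacted, the usual selectivity.

common to all: substrate 0.20 M (fed, over 4.0 min)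

|  | acid | remark | time |
|---|---|---|---|
| Wednesday's | 0.84 mM | run made earlier; the fed solution adds 0.25 times the starting volume |  |
| Friday's | 1.3 mM | run made earlier; the fed solution adds 0.25 times the starting volume |  |
| flask | 0.600 mM | the fed solution adds 0.25 times the starting volume | 15 min |

| run | time / min | substrate / % | target / % |
|---|---|---|---|
| Wednesday's | 0.833 | 21.2 | 0.6 |
| Wednesday's | 2.50 | 54.5 | 4.3 |
| Wednesday's | 4.00 | 73.7 | 9.9 |
| Wednesday's | 6.00 | 52.7 | 18.3 |
| Wednesday's | 10.0 | 30.4 | 27.3 |
| Friday's | 0.667 | 16.5 | 0.2 |
| Friday's | 1.33 | 31.7 | 2.6 |
| Friday's | 2.50 | 52.7 | 8.4 |
| Friday's | 5.00 | 58.3 | 20.0 |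
| Friday's | 10.0 | 24.7 | 35.7 |

(each reading ± 1 percentage point)

- acid is the free proton; pH is minus the decimal logarithm of its molar concentration
- charges are per starting volume, the dose included; the dosed solution carries all of it
- what was read earlier has a scatter of 1 percentage point, one standard deviation
- percentages count the whole charge, also what has not yet gone in

1. part of the substrate that has reacted at 15 min
2. pH of the solution at 15 min

- Your flask takes its substrate over 4.0 min, and the forecast expects 80 % reacted and pH 3.32 when you come at 15 min. One of its grounds is this: “The missing material forms at the same rate in both runs”.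
- My own reckoning puts that forecast and the share together: expect 28.0 % of the charge as target and 52.0 % in the gap.
- Don't lower the acid in your flask: it already has less than either run, and Friday's run, with more acid, had a larger share than Wednesday's.
- The flask gives 80.4 % reacted and pH 3.23, by these steps:

    2 substrate → self-condensation product (k = 0.00970 M⁻¹ s⁻¹)
    substrate → weak acid + target (k = 2.15 × 10⁻⁴ s⁻¹)
    weak acid ⇌ conjugate base + acid, settled at all times (K = 1.30 × 10⁻⁶ M)
    substrate + acid → weak acid + acid + target (k = 1.12 M⁻¹ s⁻¹)

- At 15.0 min the flask holds 51.4 % of the charge as self-condensation product. The share turns 80.4 % into 28.1 % target, against 28.9 % in the flask. Read at 10 min, the same flask has 67.9 % reacted, so the share gives 23.8 % target, and that flask holds 22.5 %.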